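The pentasubstituted benzene ring is cut at C2–C3 and C1–C6 (ring numbering: C1 CHO, C2 side chain, C3 OH, C4 OMe, C5 H, C6 OH). The four-carbon unit C3–C6 with its three oxygens becomes an electron-rich silyl ketene acetal diene. C1–C2, carrying the formyl group and the finished (R)-2-acetoxytridecyl chain, becomes an ynal. One regioselective Diels–Alder cycloaddition, followed by acid-induced loss of methanol and of the silyl group, forms both ring bonds, closes the arene and places all five substituents. The precursors are a 4-benzyloxy-1,3-dimethoxy-1-silyloxybutadiene made from methyl 4-chloro-3-oxobutanoate and an acetoxy ynal whose stereocentre comes from (R)-epichlorohydrin; debenzylation then gives the target.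

Key step: step 9

Remark: (R)-epichlorohydrin leads to the (R)-acetate because steps 1–3 break no bond to the stereocentre and the CIP ranking (O > CH2X > CH2-alkyl > H) stays the same throughout. The diene is used as a mixture of C3=C4 isomers, since that geometry is erased on aromatisation. The acetate is installed before the aldehyde is unmasked so that the base-sensitive ynal never meets an amine.

Step 1
Reactants: 1 1-bromodecane; 2 (R)-epichlorohydrin
Product: 4 (R)-1-chlorotridecan-2-ol, via decylmagnesium bromide 3 (not isolated)
Conditions: Mg, THF, rt; then added to 2, CuI (10 mol %), THF, −40 → −20 °C; then 1 M HCl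
Reagents that add atoms: none
Why: Copper-catalysed Grignard opening of a terminal epoxide (SN2 at the unsubstituted ring CH2) outruns attack at the C–Cl carbon, so the chain is joined without touching the stereocentre, which keeps its (R) descriptor.

Step 2
Reactants: 4 (R)-1-chlorotridecan-2-ol
Product: 5 (R)-2-undecyloxirane
Conditions: NaOH (powdered), Et2O, 0 °C → rt
Reagents that add atoms: none
Why: Intramolecular Williamson etherification of the chlorohydrin alkoxide (3-exo-tet) displaces the primary chloride, so the C–O bond at the stereocentre is retained and the (R) configuration is kept.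

Step 3
Reactants: 5 (R)-2-undecyloxirane; 6 3,3-diethoxyprop-1-yne
Product: 8 (R)-1,1-diethoxyhexadec-2-yn-5-ol, via lithium acetylide 7 (not isolated)
Conditions: 6, n-BuLi, THF, −78 °C; BF3·OEt2, −78 °C; then 5, −78 °C; aq. NH4Cl
Reagents that add atoms: none
Why: BF3-promoted opening of a terminal epoxide by a lithium acetylide occurs at the unhindered CH2 at −78 °C, where the diethyl acetal survives, and the carbinol stereocentre is again not involved.

Step 4
Reactants: 8 (R)-1,1-diethoxyhexadec-2-yn-5-ol
Product: 9 (R)-1,1-diethoxyhexadec-2-yn-5-yl acetate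
Conditions: Ac2O, pyridine, DMAP (cat.), CH2Cl2, 0 °C → rt
Reagents that add atoms: acetic anhydride, CC(=O)OC(C)=O
Why: DMAP-catalysed acylation of a secondary alcohol proceeds with retention at carbon, and the acetal and alkyne are inert to these basic conditions.

Step 5
Reactants: 9 (R)-1,1-diethoxyhexadec-2-yn-5-yl acetate
Product: 10 (R)-1-oxohexadec-2-yn-5-yl acetate
Conditions: HCO2H–H2O (9:1), CHCl3, rt
Reagents that add atoms: water, O
Why: Acid-catalysed acetal hydrolysis releases the conjugated ynal; the secondary acetate tolerates aqueous formic acid at room temperature, and the absence of base prevents loss of acetic acid across C4–C5.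

Step 6
Reactants: 11 methyl 4-chloro-3-oxobutanoate
Product: 12 methyl 4-(benzyloxy)-3-oxobutanoate
Conditions: BnOH, NaH (2.2 equiv), THF, 0 °C → rt; then 1 M HCl
Reagents that add atoms: benzyl alcohol, OCc1ccccc1
Why: Williamson-type SN2 displacement of the primary chloride by sodium benzyloxide, with the β-keto ester held as its sodium enolate by the second equivalent of base so that the ester is not attacked.

Step 7
Reactants: 12 methyl 4-(benzyloxy)-3-oxobutanoate
Product: 14 methyl (E)-4-(benzyloxy)-3-methoxybut-2-enoate, via dimethyl ketal 13 (not isolated)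
Conditions: HC(OMe)3, MeOH, H2SO4 (cat.), rt; then 130 °C, MeOH distilled off
Reagents that add atoms: trimethyl orthoformate, COC(OC)OC
Why: Acid-catalysed ketalisation with the orthoformate followed by thermal loss of methanol gives the conjugated push–pull β-methoxy enoate, the (E) isomer being the thermodynamic one as in the parent acetoacetate series.

Step 8
Reactants: 14 methyl (E)-4-(benzyloxy)-3-methoxybut-2-enoate
Product: 16 4-(benzyloxy)-1,3-dimethoxy-1-(trimethylsilyloxy)buta-1,3-diene, via lithium dienolate 15 (not isolated)
Conditions: LiN(i-Pr)2, THF, −78 °C; then Me3SiCl, −78 °C → rt; filtered under N2, used crude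
Reagents that add atoms: chlorotrimethylsilane, C[Si](C)(C)Cl
Why: Kinetic γ-deprotonation of the β-methoxy enoate (the CH2OBn group lies cis to the ester carbonyl in the (E) isomer) gives the extended dienolate, which Me3SiCl silylates on oxygen, the standard route to 1,3-dialkoxy-1-silyloxybutadienes.

Step 9
Reactants: 16 4-(benzyloxy)-1,3-dimethoxy-1-(trimethylsilyloxy)buta-1,3-diene; 10 (R)-1-oxohexadec-2-yn-5-yl acetate
Product: 19 (R)-1-[2-(benzyloxy)-6-formyl-5-hydroxy-3-methoxyphenyl]tridecan-2-yl acetate, via cyclohexadiene cycloadduct 17 (not isolated), via aryl silyl ether 18 (not isolated)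
Conditions: 16 (1.5 equiv), toluene, 0 °C → rt, no Lewis acid; then 0.5 M HCl, THF, rt
Reagents that add atoms: none
Why: The OBn-bearing diene terminus (future C3), made nucleophilic by the 3-OMe group and by vinylogous donation from the ketene acetal oxygens, bonds to the ynal β-carbon (future C2) while the ketene acetal carbon (future C6) bonds to the α-carbon (future C1) in a concerted, strongly asynchronous [4+2] cycloaddition that gives cyclohexa-1,4-diene 17. Acid then ionises the mixed ketal at C6 with loss of methanol, the C3 proton is lost to aromatise, and aryl silyl ether 18 is hydrolysed to the C6 phenol, which is hydrogen-bonded to the aldehyde. The closest known reaction type is the Diels–Alder/aromatisation of 1,3-dialkoxy-1-silyloxybutadienes with acetylenic carbonyl dienophiles. The benzene ring is the only ring closed, by intermolecular [4+2] cycloaddition (four carbons from the diene, two from the alkyne) followed by 1,4-elimination. No stereocentre is created, since the two sp3 ring carbons of 17 become aromatic, and the (R) acetate centre, two atoms from the alkyne, is untouched under neutral thermal conditions. The step needs regioselectivity and chemoselectivity for the alkyne over the aldehyde C=O: the first comes from matched polarisation (largest diene HOMO coefficient at the OBn terminus, largest ynal LUMO coefficient at the β-carbon), the second from excluding any Lewis acid, which would steer the diene to the carbonyl group.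

Step 10
Reactants: 19 (R)-1-[2-(benzyloxy)-6-formyl-5-hydroxy-3-methoxyphenyl]tridecan-2-yl acetate
Product: 20 (R)-1-(2-formyl-3,6-dihydroxy-5-methoxyphenyl)tridecan-2-yl acetate
Conditions: BCl3 (3 equiv), pentamethylbenzene (5 equiv), CH2Cl2, −78 °C; then H2O
Reagents that add atoms: none
Why: Lewis-acid debenzylation with BCl3 and the non-basic cation scavenger pentamethylbenzene cleaves aryl benzyl ethers at −78 °C, where the methyl ether (not ortho to the carbonyl), the secondary acetate and the boron-chelated hydroxy aldehyde should survive and ring benzylation is suppressed.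

Compound list
1 | 1-bromodecane | CCCCCCCCCCBr | starting material
2 | (R)-epichlorohydrin | ClC[C@H]1CO1 | starting material
3 | decylmagnesium bromide | CCCCCCCCCC[Mg]Br | intermediate
4 | (R)-1-chlorotridecan-2-ol | ClC[C@H](O)CCCCCCCCCCC | intermediate
5 | (R)-2-undecyloxirane | CCCCCCCCCCC[C@@H]1CO1 | intermediate
6 | 3,3-diethoxyprop-1-yne | C#CC(OCC)OCC | starting material
7 | (3,3-diethoxyprop-1-yn-1-yl)lithium (lithium acetylide of 6) | [Li]C#CC(OCC)OCC | intermediate
8 | (R)-1,1-diethoxyhexadec-2-yn-5-ol | CCCCCCCCCCC[C@@H](O)CC#CC(OCC)OCC | intermediate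
9 | (R)-1,1-diethoxyhexadec-2-yn-5-yl acetate | CCCCCCCCCCC[C@H](CC#CC(OCC)OCC)OC(C)=O | intermediate
10 | (R)-1-oxohexadec-2-yn-5-yl acetate | CCCCCCCCCCC[C@H](CC#CC=O)OC(C)=O | intermediate
11 | methyl 4-chloro-3-oxobutanoate | COC(=O)CC(=O)CCl | starting material
12 | methyl 4-(benzyloxy)-3-oxobutanoate | COC(=O)CC(=O)COCc1ccccc1 | intermediate
13 | methyl 4-(benzyloxy)-3,3-dimethoxybutanoate | COC(=O)CC(OC)(OC)COCc1ccccc1 | intermediate
14 | methyl (E)-4-(benzyloxy)-3-methoxybut-2-enoate | COC(=O)/C=C(/OC)COCc1ccccc1 | intermediate
15 | lithium 4-(benzyloxy)-1,3-dimethoxybuta-1,3-dien-1-olate | [Li]OC(OC)=CC(OC)=COCc1ccccc1 | intermediate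
16 | 4-(benzyloxy)-1,3-dimethoxy-1-(trimethylsilyloxy)buta-1,3-diene (mixture of double-bond isomers) | COC(O[Si](C)(C)C)=CC(OC)=COCc1ccccc1 | intermediate
17 | (R)-1-[6-(benzyloxy)-2-formyl-3,5-dimethoxy-3-(trimethylsilyloxy)cyclohexa-1,4-dien-1-yl]tridecan-2-yl acetate (mixture of ring diastereomers) | CCCCCCCCCCC[C@H](CC1=C(C=O)C(OC)(O[Si](C)(C)C)C=C(OC)C1OCc1ccccc1)OC(C)=O | intermediate
18 | (R)-1-[2-(benzyloxy)-6-formyl-3-methoxy-5-(trimethylsilyloxy)phenyl]tridecan-2-yl acetate | CCCCCCCCCCC[C@H](Cc1c(OCc2ccccc2)c(OC)cc(O[Si](C)(C)C)c1C=O)OC(C)=O | intermediate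
19 | (R)-1-[2-(benzyloxy)-6-formyl-5-hydroxy-3-methoxyphenyl]tridecan-2-yl acetate | CCCCCCCCCCC[C@H](Cc1c(OCc2ccccc2)c(OC)cc(O)c1C=O)OC(C)=O | intermediate
20 | (R)-1-(2-formyl-3,6-dihydroxy-5-methoxyphenyl)tridecan-2-yl acetate | CCCCCCCCCCC[C@H](Cc1c(O)c(OC)cc(O)c1C=O)OC(C)=O | target

Total step count: 10. Longest linear sequence: 7 steps (steps 1–5, 9, 10); the diene branch (steps 6–8) joins at step 9.

Steps most likely to fail

Step 9. The silyl ketene acetal may add to the aldehyde carbonyl (hetero-Diels–Alder or vinylogous Mukaiyama aldol) instead of the alkyne. The crowded OBn terminus may slow the cycloaddition until the diene hydrolyses. On aromatisation the silyloxy group may leave instead of methoxide, giving a C6 methyl ether; BCl3 in step 10 would cleave that ortho-carbonyl ether, so this last process corrects itself. The fallback sets out from 10 and replaces the acyclic diene by a furan diene. Commercial 4-methoxyfuran-2(5H)-one (COC1=CC(=O)OC1) would be silylated (Me3SiOTf, Et3N, CH2Cl2, 0 °C) to 4-methoxy-2-(trimethylsilyloxy)furan F1. Heating F1 with 10 in toluene should give, with the same polarity match (furan C5 to the ynal β-carbon), the oxygen-bridged adduct (R)-1-[3-formyl-6-methoxy-4-(trimethylsilyloxy)-7-oxabicyclo[2.2.1]hepta-2,5-dien-2-yl]tridecan-2-yl acetate F2. Dilute acid should open the bridge at the silyloxy-bearing bridgehead, the dienone should tautomerise to the hydroquinone, and the silyl group should be lost. This returns to the route at 20 with no benzyl ether and no step 10.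

Step 8. Deprotonation may occur at the vinylic C2–H or at the benzylic ether position instead of C4, silylation may go to carbon, or the ketene acetal may hydrolyse during isolation. The fallback sets out from 12 and uses the two-stage route to 1,3-bis(silyloxy)dienes from β-keto esters. Me3SiCl/Et3N should give methyl 4-(benzyloxy)-3-(trimethylsilyloxy)but-2-enoate F3, and LiN(i-Pr)2 then Me3SiCl should give 4-(benzyloxy)-1-methoxy-1,3-bis(trimethylsilyloxy)buta-1,3-diene F4. Cycloaddition of F4 with 10 and acid work-up, as in step 9, should give (R)-1-[2-(benzyloxy)-6-formyl-3,5-dihydroxyphenyl]tridecan-2-yl acetate F5. Its 3-OH is para to the aldehyde, not hydrogen-bonded and the more acidic, so it should be methylated selectively (MeI 1 equiv, K2CO3, acetone), returning to the route at 19.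

Step 5. The propargylic acetal is inductively deactivated and may hydrolyse slowly; forcing the acid may solvolyse the acetate; and the ynal may lose acetic acid through its C4 protons or polymerise on work-up. The fallback sets out from 5 and reaches the aldehyde by oxidation instead of hydrolysis. Opening 5 with lithiated tert-butyldimethyl(prop-2-yn-1-yloxy)silane (C#CCO[Si](C)(C)C(C)(C)C; n-BuLi, BF3·OEt2, THF, −78 °C) should give (R)-1-(tert-butyldimethylsilyloxy)hexadec-2-yn-5-ol F6. Acetylation (Ac2O, pyridine, DMAP) should give (R)-1-(tert-butyldimethylsilyloxy)hexadec-2-yn-5-yl acetate F7. HF·pyridine in THF should give (R)-1-hydroxyhexadec-2-yn-5-yl acetate F8. Oxidation with Dess–Martin periodinane (NaHCO3-buffered CH2Cl2) should return to the route at 10.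

Further compounds
F1 | step 9 | 4-methoxy-2-(trimethylsilyloxy)furan | C[Si](C)(C)Oc1cc(OC)co1
F2 | step 9 | (R)-1-[3-formyl-6-methoxy-4-(trimethylsilyloxy)-7-oxabicyclo[2.2.1]hepta-2,5-dien-2-yl]tridecan-2-yl acetate | CCCCCCCCCCC[C@H](CC1=C(C=O)C2(O[Si](C)(C)C)C=C(OC)C1O2)OC(C)=O
F3 | step 8 | methyl 4-(benzyloxy)-3-(trimethylsilyloxy)but-2-enoate | COC(=O)C=C(O[Si](C)(C)C)COCc1ccccc1
F4 | step 8 | 4-(benzyloxy)-1-methoxy-1,3-bis(trimethylsilyloxy)buta-1,3-diene | COC(O[Si](C)(C)C)=CC(O[Si](C)(C)C)=COCc1ccccc1
F5 | step 8 | (R)-1-[2-(benzyloxy)-6-formyl-3,5-dihydroxyphenyl]tridecan-2-yl acetate | CCCCCCCCCCC[C@H](Cc1c(OCc2ccccc2)c(O)cc(O)c1C=O)OC(C)=O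
F6 | step 5 | (R)-1-(tert-butyldimethylsilyloxy)hexadec-2-yn-5-ol | CCCCCCCCCCC[C@@H](O)CC#CCO[Si](C)(C)C(C)(C)C
F7 | step 5 | (R)-1-(tert-butyldimethylsilyloxy)hexadec-2-yn-5-yl acetate | CCCCCCCCCCC[C@H](CC#CCO[Si](C)(C)C(C)(C)C)OC(C)=O
F8 | step 5 | (R)-1-hydroxyhexadec-2-yn-5-yl acetate | CCCCCCCCCCC[C@H](CC#CCO)OC(C)=O
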